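(The constants come from no measurement; what happens was integrated by code.)

The time of reading came first for me: 2.5 min in the closed flask, 2.5 min on average in the west tank, and 12.5 min on average in the south tank.

| setting | south | east | west |
|---|---|---|---|
| starting material | 10 mM | 10 mM | 10 mM |
| remark | one stirred flow tank at steady state, fed with the mixture as stated, mean residence time 12.5 min | a closed flask charged with all of it at once and left for 2.5 min | a single well-mixed tank run continuously and read at steady state, 2.5 min in it on average |
| time |  | 2.5 min |  |

    starting material → target (k1 = 0.018 /s)
    starting material → side product A (k2 = 0.019 /s)
    starting material → intermediate (k3 = 0.026 /s)
    intermediate → side product B (k4 = 0.0083 /s)

- the set-up with the highest amount of target at the outlet or at the end, in percent of the starting material put in ("none" if the first two lie within 2 percentage points) (south / east / west / none)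
- amount of target at the outlet or at the end, in percent of the starting material put in, south
- amount of target at the outlet or at the end, in percent of the starting material put in, east
- amount of target at the outlet or at the end, in percent of the starting material put in, west

I followed one molecule of starting material. Each step leaving it is first order in starting material, so its chance of taking the step to target stays the same throughout. That chance is the constant of the first step over the sum of the constants leaving starting material, and it came to 28.6%. I call it the fork share, the chance that a reacting molecule of starting material becomes target; the usual term is selectivity. Target is not consumed in the scheme, so target is the fork share times the fraction converted, and the fork share is my bound from above.

For the bound from below I took the west tank. Starting material lives 0.265 min on average, and a tank leaves the fraction one over one plus stay per lifetime unreacted. That gave 25.8% of the charge for the west tank. The south tank has a longer stay, and the closed flask converts more than the west tank in the same time, so both stand above that bound. Tightened, they gave 28.0% for the south tank and 28.6% for the closed flask. Those two lie 0.60 percentage points apart, less than the margin, so I committed to no winner.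

The forecast gave 28% south, 28.6% east, 25.8% west and the choice none, holding that the “yields therefore just follow conversion”. Its west value stands on my lower bound and its east value on my upper bound, to the digits printed. The simulation gave 28.0% south, 28.6% east, 25.8% west and the choice none.

Held against the lifetime of starting material, 0.265 min, the south tank's stay is 47.2 lifetimes and the west tank's is 9.43. In the south tank 2.07% of the charge stood unreacted, and the fork share of the converted part is 28.0% of the charge, beside the 28.0% of target there. The closed flask, left until 25.0 min, held 28.6% target against a fork share of 28.6%.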